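**Retrosynthetic overview**

1. Rings: A = phenol ring of the benzofuran (OH, geranyl); B = its furan ring; C = benzene ring of the 2,3-dihydrobenzofuran; D = the dihydrofuran ring (O1, C2, C3, C3a, C7a).
2. Last disconnection, ring B: Sonogashira coupling and 5-endo-dig O-cyclisation of 2-geranyl-4-iodoresorcinol (ring A) onto an ethynyl group at C4 of the ring C/D unit.
3. Key disconnection, ring D at C2–C3: catalyst-controlled intramolecular carbene C–H alkylation of an achiral aldehyde tosylhydrazone whose ortho ether is ArO–CH2–C(CH3)2OH (phenol plus isobutylene oxide). This creates the only stereocentre.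
4. Enabling feature: C3 is a benzylic CH2 on C3a, and C2 carries one H and the ring oxygen O1. A carbene at C3 therefore meets the O1-activated C2–H bonds of the ether in a 1,5 relationship (C3, C3a, C7a, O1, C2), and the tertiary carbinol carbon offers no competing hydrogen.
5. Order of ring formation: rings A and C come from resorcinol and 5-bromoresorcinol; ring D is closed in step 5; ring B in step 12.

Key step: step 5

Remark: Co(P*) is the divalent cobalt complex of the D2-symmetric chiral amidoporphyrin 5,15-bis(3,5-di-tert-butylphenyl)-10,20-bis[2,6-bis(2,2-dimethylcyclopropanecarboxamido)phenyl]porphyrin (dianion). Its sense of induction for ether 7 cannot be assigned in advance, so the ligand antipode that gives (R) at C2 is assumed to be chosen in a test run.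

**Route**

Step 1
Reactants: 1 5-bromoresorcinol
Product: 3 2-bromo-4,6-dihydroxybenzaldehyde, via iminium salt 2 (not isolated)
Conditions: POCl3, DMF, MeCN, 0 °C to rt; then H2O, 50 °C
Reagents that add atoms: N,N-dimethylformamide CN(C)C=O; water O
Why: Vilsmeier–Haack formylation should attack the ring position para to one hydroxyl and ortho to the other (next to bromine), as 5-alkylresorcinols do, and hydrolysis of iminium salt 2 should give the aldehyde.

Step 2
Reactants: 3 2-bromo-4,6-dihydroxybenzaldehyde
Product: 4 2-bromo-6-hydroxy-4-(methoxymethoxy)benzaldehyde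
Conditions: MOMCl (1.05 equiv), K2CO3, acetone, 0 °C to rt
Reagents that add atoms: chloromethyl methyl ether COCCl
Why: Williamson-type O-alkylation should take the more acidic 4-hydroxyl selectively, because the 6-hydroxyl is held in a hydrogen bond to the aldehyde.

Step 3
Reactants: 4 2-bromo-6-hydroxy-4-(methoxymethoxy)benzaldehyde; 5 2,2-dimethyloxirane
Product: 6 2-bromo-6-(2-hydroxy-2-methylpropoxy)-4-(methoxymethoxy)benzaldehyde
Conditions: K2CO3 (0.3 equiv), DMF, 90 °C, sealed tube
Reagents that add atoms: none
Why: Base-catalysed SN2 opening of the epoxide by the phenoxide at the unsubstituted CH2 should give the achiral aryl ether with the complete tertiary carbinol side chain; the MOM ether, aldehyde and aryl bromide are stable to carbonate.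

Step 4
Reactants: 6 2-bromo-6-(2-hydroxy-2-methylpropoxy)-4-(methoxymethoxy)benzaldehyde
Product: 7 (E)-N'-{[2-bromo-6-(2-hydroxy-2-methylpropoxy)-4-(methoxymethoxy)phenyl]methylidene}-4-methylbenzenesulfonohydrazide
Conditions: TsNHNH2, MeOH, rt to 50 °C
Reagents that add atoms: p-toluenesulfonyl hydrazide Cc1ccc(cc1)S(=O)(=O)NN
Why: Condensation of the aldehyde with the sulfonyl hydrazide should give the crystalline N-tosylhydrazone, the carbene precursor of a Bamford–Stevens reaction, without acid that would touch the MOM ether.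

Step 5
Reactants: 7 (E)-N'-{[2-bromo-6-(2-hydroxy-2-methylpropoxy)-4-(methoxymethoxy)phenyl]methylidene}-4-methylbenzenesulfonohydrazide
Product: 9 2-[(2R)-4-bromo-6-(methoxymethoxy)-2,3-dihydro-1-benzofuran-2-yl]propan-2-ol, via aryldiazomethane 8 (not isolated)
Conditions: Co(P*) (2 mol %), Cs2CO3 (2 equiv), 1,4-dioxane, 60 °C
Reagents that add atoms: none
Why: Cs2CO3 turns 7 into aryldiazomethane 8 (Bamford–Stevens), which Co(P*), a divalent cobalt metalloradical, converts with loss of N2 into a trivalent cobalt carbene radical centred on the future C3; this radical abstracts a hydrogen from the O–CH2 group through a six-membered transition state (1,5-hydrogen atom transfer), and the α-alkoxyalkyl radical so formed at the future C2 attacks the cobalt-bound benzylic carbon, breaking the Co–C bond and releasing Co(P*). The closest known reaction type is the enantioselective metalloradical 1,5-C–H alkylation with aryldiazomethanes generated in situ from aldehyde tosylhydrazones (2-substituted indolines and related five-membered rings), backed by Rh2(O2CR*)4-catalysed insertions of ortho-alkoxyaryl carbenes into ether C–H bonds that give 2,3-dihydrobenzofurans. Ring D is closed at C2–C3 in a 5-exo-tet radical substitution. The only new stereocentre, C2, is set under catalyst control: substrate 7 is achiral, the chiral amide pocket of P* distinguishes the two enantiotopic O–CH2 hydrogens and the caged radical closes before it can rotate, so the ligand antipode alone decides for (R). The step needs site selectivity among the C–H bonds, which the substrate secures because only the two O–CH2 hydrogens are both 1,5 to the carbene carbon and weakened by O1, while the methyl and hydroxyl hydrogens are 1,7, the carbinol carbon has no hydrogen and the MOM group sits para and out of reach. It also needs chemoselectivity against azine and stilbene formation, secured by slow release of 8 at 60 °C, and the aryl bromide, MOM ether and free tertiary alcohol are inert to this radical manifold.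

Step 6
Reactants: 9 2-[(2R)-4-bromo-6-(methoxymethoxy)-2,3-dihydro-1-benzofuran-2-yl]propan-2-ol; 10 ethynyltrimethylsilane
Product: 11 2-[(2R)-6-(methoxymethoxy)-4-[(trimethylsilyl)ethynyl]-2,3-dihydro-1-benzofuran-2-yl]propan-2-ol
Conditions: PdCl2(PPh3)2 (5 mol %), CuI (10 mol %), Et3N, DMF, 80 °C, sealed tube
Reagents that add atoms: none
Why: Sonogashira coupling (zerovalent palladium inserts into the C4–Br bond, the copper acetylide transmetalates) should install the two carbons of the future furan ring B without touching the C2 stereocentre or the free tertiary alcohol.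

Step 7
Reactants: 11 2-[(2R)-6-(methoxymethoxy)-4-[(trimethylsilyl)ethynyl]-2,3-dihydro-1-benzofuran-2-yl]propan-2-ol
Product: 12 (2R)-2-(2-hydroxypropan-2-yl)-4-[(trimethylsilyl)ethynyl]-2,3-dihydro-1-benzofuran-6-ol
Conditions: HCl (1 M), MeOH, 40 °C
Reagents that add atoms: none
Why: Acid-catalysed transacetalisation to methanol should free the phenol at a stage where no geranyl group is present; the silylalkyne, the tertiary alcohol (β to the ring oxygen, hard to ionise) and the non-epimerisable C2 centre should survive dilute acid.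

Step 8
Reactants: 13 resorcinol
Product: 14 1,3-bis(methoxymethoxy)benzene
Conditions: NaH, MOMCl, DMF, 0 °C to rt
Reagents that add atoms: chloromethyl methyl ether COCCl
Why: Double Williamson etherification of the bis-phenoxide should give the bis-acetal, whose two OMOM groups direct the metalations that follow.

Step 9
Reactants: 14 1,3-bis(methoxymethoxy)benzene; 15 geranyl bromide
Product: 17 2-[(2E)-3,7-dimethylocta-2,6-dien-1-yl]-1,3-bis(methoxymethoxy)benzene, via aryllithium 16 (not isolated)
Conditions: n-BuLi, THF, 0 °C to rt; then CuI (10 mol %), 15, −78 °C to rt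
Reagents that add atoms: none
Why: Directed ortho-metalation between the two OMOM groups followed by copper-assisted SN2 allylation at the primary carbon of geranyl bromide should place the geranyl chain at C2 with the E alkene intact.

Step 10
Reactants: 17 2-[(2E)-3,7-dimethylocta-2,6-dien-1-yl]-1,3-bis(methoxymethoxy)benzene
Product: 19 2-[(2E)-3,7-dimethylocta-2,6-dien-1-yl]-4-iodo-1,3-bis(methoxymethoxy)benzene, via aryllithium 18 (not isolated)
Conditions: s-BuLi, TMEDA, THF, −78 °C; then I2, −78 °C
Reagents that add atoms: iodine II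
Why: A second, kinetically controlled directed ortho-metalation next to one OMOM group (ring deprotonation being preferred over the benzylic-allylic CH2 at −78 °C) and iodine quench should give the aryl iodide without any electrophilic iodination of the alkenes.

Step 11
Reactants: 19 2-[(2E)-3,7-dimethylocta-2,6-dien-1-yl]-4-iodo-1,3-bis(methoxymethoxy)benzene
Product: 20 2-[(2E)-3,7-dimethylocta-2,6-dien-1-yl]-4-iodobenzene-1,3-diol
Conditions: HCl (0.5 M), MeOH, rt
Reagents that add atoms: none
Why: Mild acid-catalysed transacetalisation of both MOM ethers to methanol should free the resorcinol at room temperature, below the acidity needed to protonate the trisubstituted alkenes.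

Step 12
Reactants: 12 (2R)-2-(2-hydroxypropan-2-yl)-4-[(trimethylsilyl)ethynyl]-2,3-dihydro-1-benzofuran-6-ol; 20 2-[(2E)-3,7-dimethylocta-2,6-dien-1-yl]-4-iodobenzene-1,3-diol
Product: 23 mulberrofuran X, via terminal alkyne 21 (not isolated), via diarylalkyne 22 (not isolated)
Conditions: PdCl2(PPh3)2 (5 mol %), CuI (10 mol %), CsF (2.5 equiv), Et3N, DMF, rt to 80 °C, argon
Reagents that add atoms: none
Why: Fluoride desilylation should release alkyne 21 slowly, Sonogashira coupling at the aryl iodide should give the ortho-alkynylphenol 22, and the hydroxyl ortho to the alkyne should add 5-endo-dig under Cu/Pd activation (Castro–Stephens-type benzofuran synthesis) to close ring B, the other hydroxyls being unable to reach the alkyne and the C2 stereocentre being untouched.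

**Compound list**

1 | 5-bromoresorcinol (5-bromobenzene-1,3-diol) | Oc1cc(O)cc(Br)c1 | starting material
2 | N-[(2-bromo-4,6-dihydroxyphenyl)methylidene]-N-methylmethanaminium chloride (Vilsmeier iminium salt) | C[N+](C)=Cc1c(O)cc(O)cc1Br.[Cl-] | intermediate
3 | 2-bromo-4,6-dihydroxybenzaldehyde | O=Cc1c(O)cc(O)cc1Br | intermediate
4 | 2-bromo-6-hydroxy-4-(methoxymethoxy)benzaldehyde | COCOc1cc(O)c(C=O)c(Br)c1 | intermediate
5 | 2,2-dimethyloxirane (isobutylene oxide) | CC1(C)CO1 | starting material
6 | 2-bromo-6-(2-hydroxy-2-methylpropoxy)-4-(methoxymethoxy)benzaldehyde | COCOc1cc(OCC(C)(C)O)c(C=O)c(Br)c1 | intermediate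
7 | (E)-N'-{[2-bromo-6-(2-hydroxy-2-methylpropoxy)-4-(methoxymethoxy)phenyl]methylidene}-4-methylbenzenesulfonohydrazide | COCOc1cc(OCC(C)(C)O)c(/C=N/NS(=O)(=O)c2ccc(C)cc2)c(Br)c1 | intermediate
8 | 1-bromo-2-(diazomethyl)-3-(2-hydroxy-2-methylpropoxy)-5-(methoxymethoxy)benzene (aryldiazomethane) | COCOc1cc(OCC(C)(C)O)c(C=[N+]=[N-])c(Br)c1 | intermediate
9 | 2-[(2R)-4-bromo-6-(methoxymethoxy)-2,3-dihydro-1-benzofuran-2-yl]propan-2-ol | COCOc1cc(Br)c2C[C@H](C(C)(C)O)Oc2c1 | intermediate
10 | ethynyltrimethylsilane | C#C[Si](C)(C)C | starting material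
11 | 2-[(2R)-6-(methoxymethoxy)-4-[(trimethylsilyl)ethynyl]-2,3-dihydro-1-benzofuran-2-yl]propan-2-ol | COCOc1cc(C#C[Si](C)(C)C)c2C[C@H](C(C)(C)O)Oc2c1 | intermediate
12 | (2R)-2-(2-hydroxypropan-2-yl)-4-[(trimethylsilyl)ethynyl]-2,3-dihydro-1-benzofuran-6-ol | Oc1cc(C#C[Si](C)(C)C)c2C[C@H](C(C)(C)O)Oc2c1 | intermediate
13 | resorcinol (benzene-1,3-diol) | Oc1cccc(O)c1 | starting material
14 | 1,3-bis(methoxymethoxy)benzene | COCOc1cccc(OCOC)c1 | intermediate
15 | geranyl bromide ((2E)-1-bromo-3,7-dimethylocta-2,6-diene) | CC(C)=CCC/C(C)=C/CBr | starting material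
16 | [2,6-bis(methoxymethoxy)phenyl]lithium | COCOc1cccc(OCOC)c1[Li] | intermediate
17 | 2-[(2E)-3,7-dimethylocta-2,6-dien-1-yl]-1,3-bis(methoxymethoxy)benzene | CC(C)=CCC/C(C)=C/Cc1c(OCOC)cccc1OCOC | intermediate
18 | {3-[(2E)-3,7-dimethylocta-2,6-dien-1-yl]-2,4-bis(methoxymethoxy)phenyl}lithium | CC(C)=CCC/C(C)=C/Cc1c(OCOC)ccc([Li])c1OCOC | intermediate
19 | 2-[(2E)-3,7-dimethylocta-2,6-dien-1-yl]-4-iodo-1,3-bis(methoxymethoxy)benzene | CC(C)=CCC/C(C)=C/Cc1c(OCOC)ccc(I)c1OCOC | intermediate
20 | 2-[(2E)-3,7-dimethylocta-2,6-dien-1-yl]-4-iodobenzene-1,3-diol (2-geranyl-4-iodoresorcinol) | CC(C)=CCC/C(C)=C/Cc1c(O)ccc(I)c1O | intermediate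
21 | (2R)-4-ethynyl-2-(2-hydroxypropan-2-yl)-2,3-dihydro-1-benzofuran-6-ol | Oc1cc(C#C)c2C[C@H](C(C)(C)O)Oc2c1 | intermediate
22 | 2-[(2E)-3,7-dimethylocta-2,6-dien-1-yl]-4-{[(2R)-6-hydroxy-2-(2-hydroxypropan-2-yl)-2,3-dihydro-1-benzofuran-4-yl]ethynyl}benzene-1,3-diol | CC(C)=CCC/C(C)=C/Cc1c(O)ccc(C#Cc2cc(O)cc3c2C[C@H](C(C)(C)O)O3)c1O | intermediate
23 | mulberrofuran X, (2R)-4-{7-[(2E)-3,7-dimethylocta-2,6-dien-1-yl]-6-hydroxy-1-benzofuran-2-yl}-2-(2-hydroxypropan-2-yl)-2,3-dihydro-1-benzofuran-6-ol | CC(C)=CCC/C(C)=C/Cc1c(O)ccc2cc(-c3cc(O)cc4c3C[C@H](C(C)(C)O)O4)oc12 | target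

**Step count and risks**

Total step count: 12. Longest linear sequence: 8 steps (steps 1 to 7, then step 12).

Steps most likely to fail:

Step 5. The carbene carbon sits between two ortho substituents and the O–CH2 site is next to a quaternary carbon, so hydrogen abstraction may be slow. Bimolecular decay of the diazo compound (azine and stilbene formation) could then overtake ring closure, or enantiodiscrimination in the ring closure could be weak. The fallback keeps the ring closure at the same C2–C3 bond but makes it a condensation and sets the stereocentre by hydrogenation. It sets out from 4: Rap–Stoermer reaction with ethyl bromoacetate (K2CO3, DMF, 100 °C; O-alkylation, then intramolecular aldol condensation of the aryloxyacetate onto the aldehyde) should give ethyl 4-bromo-6-(methoxymethoxy)-1-benzofuran-2-carboxylate F1. Addition of MeMgBr (THF, 0 °C) should give 2-[4-bromo-6-(methoxymethoxy)-1-benzofuran-2-yl]propan-2-ol F2. Asymmetric hydrogenation of the furan C2=C3 bond with the chiral ruthenium N-heterocyclic carbene catalyst made from Ru(cod)(2-methylallyl)2, SINpEt·HBF4 (1,3-bis[1-(naphthalen-1-yl)ethyl]-4,5-dihydroimidazolium tetrafluoroborate, antipode chosen for (R)) and KOtBu under H2 should then give 9, where the route is rejoined before step 6.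

Step 12. With three free phenols in the pot, oxidative homocoupling of the released alkyne, deactivation of the catalysts by phenoxides, or stalling at the uncyclised diarylalkyne may lower the throughput of the cascade. The fallback separates coupling from ring closure and masks ring A. It sets out from 20 and 12: acetylation of 20 (Ac2O, pyridine) should give 2-[(2E)-3,7-dimethylocta-2,6-dien-1-yl]-4-iodo-1,3-phenylene diacetate F3, and 12 is desilylated on its own (K2CO3, MeOH, rt) to the isolated alkyne 21. Sonogashira coupling of F3 with 21 (PdCl2(PPh3)2, CuI, Et3N, THF, rt) should give the diarylalkyne diacetate 2-[(2E)-3,7-dimethylocta-2,6-dien-1-yl]-4-{[(2R)-6-hydroxy-2-(2-hydroxypropan-2-yl)-2,3-dihydro-1-benzofuran-4-yl]ethynyl}-1,3-phenylene diacetate F4. Methanolysis of the acetates (K2CO3, MeOH, then Cs2CO3, DMF, 60 °C) should free the phenoxide, which adds to the alkyne 5-endo-dig and arrives at 23.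

Step 11. Protonation of a trisubstituted alkene during acetal cleavage may lead to cyclisation of the freed phenol onto the geranyl chain (chroman formation) or to addition of methanol. The fallback replaces the acid-labile directing group by a fluoride-labile one. It sets out from 13: resorcinol with SEMCl and NaH (DMF) should give 1,3-bis{[2-(trimethylsilyl)ethoxy]methoxy}benzene F5. Lithiation with n-BuLi (THF, 0 °C) should give (2,6-bis{[2-(trimethylsilyl)ethoxy]methoxy}phenyl)lithium F6, which with 15 and CuI (10 mol %) should give 2-[(2E)-3,7-dimethylocta-2,6-dien-1-yl]-1,3-bis{[2-(trimethylsilyl)ethoxy]methoxy}benzene F7. A second lithiation (s-BuLi, TMEDA, THF, −78 °C) should give (3-[(2E)-3,7-dimethylocta-2,6-dien-1-yl]-2,4-bis{[2-(trimethylsilyl)ethoxy]methoxy}phenyl)lithium F8, and iodine quench should give 2-[(2E)-3,7-dimethylocta-2,6-dien-1-yl]-4-iodo-1,3-bis{[2-(trimethylsilyl)ethoxy]methoxy}benzene F9. Tetrabutylammonium fluoride (THF/DMPU, 60 °C) should then cleave both groups without acid and give 20, where the route is rejoined before step 12.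

**Further compounds**

F1 | step 5 | ethyl 4-bromo-6-(methoxymethoxy)-1-benzofuran-2-carboxylate | CCOC(=O)c1cc2c(Br)cc(OCOC)cc2o1
F2 | step 5 | 2-[4-bromo-6-(methoxymethoxy)-1-benzofuran-2-yl]propan-2-ol | CC(C)(O)c1cc2c(Br)cc(OCOC)cc2o1
F3 | step 12 | 2-[(2E)-3,7-dimethylocta-2,6-dien-1-yl]-4-iodo-1,3-phenylene diacetate | CC(C)=CCC/C(C)=C/Cc1c(OC(C)=O)ccc(I)c1OC(C)=O
F4 | step 12 | 2-[(2E)-3,7-dimethylocta-2,6-dien-1-yl]-4-{[(2R)-6-hydroxy-2-(2-hydroxypropan-2-yl)-2,3-dihydro-1-benzofuran-4-yl]ethynyl}-1,3-phenylene diacetate | CC(C)=CCC/C(C)=C/Cc1c(OC(C)=O)ccc(C#Cc2cc(O)cc3c2C[C@H](C(C)(C)O)O3)c1OC(C)=O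
F5 | step 11 | 1,3-bis{[2-(trimethylsilyl)ethoxy]methoxy}benzene | C[Si](C)(C)CCOCOc1cccc(OCOCC[Si](C)(C)C)c1
F6 | step 11 | (2,6-bis{[2-(trimethylsilyl)ethoxy]methoxy}phenyl)lithium | C[Si](C)(C)CCOCOc1cccc(OCOCC[Si](C)(C)C)c1[Li]
F7 | step 11 | 2-[(2E)-3,7-dimethylocta-2,6-dien-1-yl]-1,3-bis{[2-(trimethylsilyl)ethoxy]methoxy}benzene | CC(C)=CCC/C(C)=C/Cc1c(OCOCC[Si](C)(C)C)cccc1OCOCC[Si](C)(C)C
F8 | step 11 | (3-[(2E)-3,7-dimethylocta-2,6-dien-1-yl]-2,4-bis{[2-(trimethylsilyl)ethoxy]methoxy}phenyl)lithium | CC(C)=CCC/C(C)=C/Cc1c(OCOCC[Si](C)(C)C)ccc([Li])c1OCOCC[Si](C)(C)C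
F9 | step 11 | 2-[(2E)-3,7-dimethylocta-2,6-dien-1-yl]-4-iodo-1,3-bis{[2-(trimethylsilyl)ethoxy]methoxy}benzene | CC(C)=CCC/C(C)=C/Cc1c(OCOCC[Si](C)(C)C)ccc(I)c1OCOCC[Si](C)(C)C
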